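Epsilon had already crossed your mark, so I answered from the runs. You guessed that the larger precatalyst charge in the flask would carry the excess past 80%.

| setting | delta | epsilon | flask |
|---|---|---|---|
| left-handed substrate | 0.64 M | 0.64 M | 0.64 M |
| right-handed substrate | 0.64 M | 0.64 M | 0.64 M |
| reagent | 0.704 M | 0.704 M | 0.704 M |
| precatalyst | 0.45 mM | 0.68 mM | 0.90 mM |
| added ligand | 1.6 mM | 1.6 mM | 1.6 mM |
| remark | run made earlier | run made earlier |  |
| time |  |  | 3.0 min |

- delta (time / min: right-handed substrate / %, left-handed substrate / %, left-handed product / %): 0.200: 50.7, 46.8, 3.6; 0.500: 49.4, 38.7, 10.8; 1.00: 49.5, 24.3, 27.6; 1.50: 47.7, 16.8, 35.8; 2.00: 50.4, 10.8, 40.0; 3.00: 47.9, 4.7, 43.2; 4.00: 49.4, 5.5, 44.3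
- epsilon (time / min: right-handed substrate / %, left-handed substrate / %, left-handed product / %): 0.200: 50.9, 45.5, 2.9; 0.500: 49.8, 34.5, 17.3; 1.00: 49.9, 16.6, 30.3; 1.50: 51.0, 10.4, 36.2; 2.00: 48.3, 7.9, 44.8; 3.00: 51.2, 2.9, 45.9; 4.00: 48.4, 1.3, 47.3

(each reading ± 1 percentage point)

- whether the excess of right-handed substrate over left-handed substrate among what is left of the two reaches 80% by 3.0 min (no / yes)
- the highest excess of right-handed substrate over left-handed substrate among what is left of the two up to 3.0 min

- free catalyst is single-handed; left-handed substrate and right-handed substrate are mirror images of each other, charged as a racemate, each of them at the stated concentration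

I reckoned with what was left and not with what was made. The excess (the enantiomeric excess) can be written with a single ratio, and so can the level wanted:

left-handed left / right-handed left at the mark = (1 − 80%) / (1 + 80%) = 0.111

I called this the mark ratio, the left-handed substrate left per right-handed substrate left at which the excess reaches the level wanted. Then I held the readings against it:

delta, 3.00 min: 4.7% / 47.9% = 0.0981

epsilon, 3.00 min: 2.9% / 51.2% = 0.0566, an excess of 89.3%

Both stood under the mark ratio, delta narrowly. Going from delta to epsilon had lowered the ratio at that time, and the flask charged more precatalyst than epsilon, 0.90 mM against 0.68 mM. So I committed to yes, with an excess of about 89.3% or a little over, though a scatter of 1 percentage point on a reading of 2.9% left that soft.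

The forecast, higher than mine, gave yes and 93%, reasoning that “selectivity is very high”.

The flask gave yes and 89.3%, and it reached the mark at 1.94 min.

    reagent + free catalyst + left-handed substrate → free catalyst + left-handed product (k = 460 /M²/s)
    free catalyst → spent catalyst (k = 0.00780 /s)
    reagent + free catalyst + right-handed substrate → free catalyst + right-handed product (k = 3.90 /M²/s)
    free catalyst + added ligand ⇌ idle complex, settled at all times (K = 1300 /M)
    precatalyst → free catalyst (k = 0.0170 /s)

Turned back, that top excess was a ratio of 0.0563 in the flask, under the mark ratio of 0.111. In the flask the reagent was down to 12% of its charge at 3.00 min, and that running short was the largest single effect on the part of the two substrates reacted by then. The same flask run without the running short had reacted 54.5% of the two substrates charged, against 48.5%.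

Readings and results are simulated for an exercise, noise included.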